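Zeta is the flask asked about, followed so far to 3.00 d. Eta is the same charge with less free catalyst. In both, the solid reagent starts undissolved.

all flasks: left-handed substrate 0.12 M; right-handed substrate 0.12 M
- zeta: solid reagent 0.24 M; free catalyst 1.1 mM; the very flask that is asked about, followed so far
- eta: solid reagent 0.24 M; free catalyst 0.74 mM; run made earlier
- flask: solid reagent 0.240 M; free catalyst 1.1 mM; time 10 d

| zeta: time / d | zeta: left-handed product / % | eta: time / d | eta: left-handed product / % |
|---|---|---|---|
| 0.250 | 0 | 0.500 | 0.6 |
| 0.500 | 0 | 1.25 | 0.3 |
| 1.25 | 1.5 | 2.50 | 2.9 |
| 3.00 | 5.1 | 4.00 | 6.2 |

(standard deviation of a reading: 0.5 percentage points)

- free catalyst is single-handed; left-handed substrate and right-handed substrate are mirror images of each other, charged as a racemate, each of them at the stated concentration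
- as a solid, counted per litre of solution: solid reagent
- at the start none of the solid reagent is in solution

- amber: doubling the dissolution coefficient of the solid reagent, all else as stated
- violet: doubling the solubility of the solid reagent, all else as stated
- teal: doubling the amount of free catalyst, all else as stated

- how much left-handed product there is at 10 d, in percent of the left-handed substrate and right-handed substrate together charged
- the change that raises the amount of left-handed product at 10 d, in percent of the left-handed substrate and right-handed substrate together charged most ("none" if none brings more than 2 percentage points) (amber / violet / teal / none)
- amount of left-handed product at 10 d, in percent of the left-handed substrate and right-handed substrate together charged, after amber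

Both runs stay near zero, then climb. Between its last two readings, left-handed product in zeta rises by 0.0206 d⁻¹ as a fraction of the total charge, and in eta by 0.0220 d⁻¹. The catalyst differs by a factor of 1.49, but the slopes stand at a ratio of 0.936. So I read dissolving as the rate-limiting step and expect amber or violet to beat teal. Zeta's slope, run on from its last reading, gives 19.5%. The weak link is that slope: two readings, each with a scatter of 0.5 percentage points. Eta supplies a separate measure, so I take the mean, 0.0213 d⁻¹, as the feed slope: the fraction of the total charge becoming left-handed product per day on the straight stretch. From zeta's last reading it gives 20.0%.

The forecast says 18%, below my number, with violet best and 30% after amber, on this ground: “the steady rate is set by dissolution of the solid”.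

The flask gives 19.4%, with violet best and 29.9% after amber, so the forecast stands.

    partner + free catalyst + left-handed substrate → free catalyst + left-handed product (k = 280 M⁻² h⁻¹)
    partner + free catalyst + right-handed substrate → free catalyst + right-handed product (k = 150 M⁻² h⁻¹)
    solid reagent ⇌ partner, rate k3*(cs3 - [partner]) while solid is left; crystals form when [partner] > cs3 (solubility = 38.0 mM, k = 0.0110 h⁻¹)
    partner + free catalyst → spent catalyst (k = 0.00850 M⁻¹ h⁻¹)

Between 5.00 d and 10.0 d, the flask gains left-handed product at 0.0198 d⁻¹ as a fraction of the total charge, against a feed slope of 0.0213 d⁻¹. The flask is not at rest at 10 d: 61% of the charged left-handed substrate remains. The feed slope projected to 100 d gives 212%, beyond the cap of 50.0%, and the computed left-handed product there is 49.9% of the total charge, with left-handed substrate at 0.0726% of the total charge. With the other amounts and the time held, the nearest amounts of free catalyst that move the left-handed product at 10 d by 5 points are 0.434 mM and 7.05 mM.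

For the same flask stopped at 4.0 d, the feed slope from zeta's last reading gives 7.23%; that computed flask holds 7.40% left-handed product.

The data stem from a simulated flask on assumed constants, and the scatter is random.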